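Watch c_G in mM, not only in percent: the reckoning below runs in mM.

- Monday's: L 20 mM; the very flask that is asked about, followed so far
- flask: L 20 mM; time 6.0 h

Monday's run (percent of the L charged)

| time / h | G / % |
|---|---|
| 0.667 | 10.5 |
| 0.833 | 11.0 |
| 1.00 | 11.9 |
| 1.33 | 12.9 |
| 2.00 | 13.7 |
| 2.50 | 14.7 |
| 3.00 | 15.6 |

(each reading ± 0.5 percentage points)

- percentages count the L that a species holds: one Z counts as two
- G is meant together with its Q
- solid, in amounts per volume of the solution: Q
- candidate steps: L -> D; E <-> G; Q <-> G; 2 L -> Z; L <-> E

* time up to 6.0 h at which G stands highest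
* the amount of G, in percent of the L charged, at that time

In Monday's flask, G first climbs fast and later slowly:

early speed = 3.15 mM h⁻¹

late speed, from 2.00 h to 3.00 h, = 0.380 mM h⁻¹

Extreme one: L passes to G singly and nothing else takes it. The speed then sinks with the charge used, to 2.66 mM h⁻¹, yet the readings show far less. Extreme two: another route empties L at once and G stops dead, yet the readings still climb. Monday's flask lies between, nearer the second, and the candidate is L pairing to Z, whose rate goes with c_L squared.

So I take the last reading as the escape amount, my estimate of the c_G that gets through while the pairing takes most of L: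

escape amount = 3.12 mM

The step between E and G runs both ways, so G can flow back, and I expect a top near 3.00 h at about 15.6%. The forecast says 6 h and 20%, “still rising, so the maximum is at the end of the window”.

The flask peaks at 2.82 h with 14.8%.

    L → D (k = 7.30 × 10⁻⁷ s⁻¹)
    E ⇌ G (K = 4.80, k = 3.40 × 10⁻⁴ s⁻¹)
    Q ⇌ G, rate k3*(cs3 - [G]) while solid is left; crystals form when [G] > cs3 (solubility = 9.70 mM, k = 0.0270 s⁻¹)
    2 L → Z (k = 0.0620 M⁻¹ s⁻¹)
    L ⇌ E (K = 0.700, k = 7.40 × 10⁻⁴ s⁻¹)

The escape amount of 3.12 mM leaves 16.9 mM of the charge in other forms, and in this flask at 2.81 h Z holds 77.8%. Take away the step from two L to Z and the highest G in this flask goes from 14.8% to 70.5%. At 80 mM, the escape amount held fixed gives 3.90%, and the percentage held fixed gives 15.6%. The computed neighbour reaches 5.85%, between the two.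

The numbers in the tables are simulated from invented constants; noise was put on by code.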